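**Retrosynthetic overview**
- The target is reached from its ring B bis(methyl ether) by cleaving the two methyl ethers ortho to the ring B ketone; the ring A methoxy group stays. The bis(methyl ether) comes from its side-chain ketal by hydrolysis.
- Ring B is disconnected into a 3-acyl-4-methoxy-6-alkyl-2-pyranone and 1,1-dimethoxyethene: (4+2) cycloaddition, then loss of CO2 and methanol.
- The feature used: in ring B the acyl-bearing carbon C1 sits between the two oxygen-bearing carbons C2 and C6, and the CH2 substituent is at C4, para to the acyl group. This is pyranone C3 (acyl), C4 (O), C5 (H) and C6 (CH2), with the lactone C(=O)–O unit replaced by the CH=C(O) unit of the ketene acetal.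
- The pyranone comes from triacetic acid lactone: acylation at the methyl group with methyl 4-methoxybenzoate, ketalisation, C3-acylation with 4-methylpentanoic acid, O-methylation.
- Ring order: ring A and the pyranone ring are bought; ring B is the only ring formed, in step 5, from the pyranone ring.

Key step: step 5

Remark: the target has no stereocentre. The side-chain aryl ketone is carried as its 1,3-dioxolane from step 2 to step 6. Its α-CH2 group, once attached to the pyranone, is a vinylogous β-dicarbonyl C–H acid that would add to the ketene acetal and compete in the acylation and methylation steps.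

**Route**

Step 1
Reactants: 1 4-hydroxy-6-methyl-2H-pyran-2-one (triacetic acid lactone); 2 methyl 4-methoxybenzoate
Product: 3 4-hydroxy-6-[2-(4-methoxyphenyl)-2-oxoethyl]-2H-pyran-2-one
Conditions: LiN(i-Pr)2 (3.2 equiv), THF, −78 → 0 °C; then 2, −78 °C → rt; 1 M HCl
Reagents that add atoms: none
Why: The dilithio derivative of 1 reacts with electrophiles at its CH2 terminus, and Claisen-type acylation by the non-enolisable ester 2 should give the 2-oxoethyl side chain, the third equivalent of base taking up the more acidic product.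

Step 2
Reactants: 3 4-hydroxy-6-[2-(4-methoxyphenyl)-2-oxoethyl]-2H-pyran-2-one
Product: 4 4-hydroxy-6-{[2-(4-methoxyphenyl)-1,3-dioxolan-2-yl]methyl}-2H-pyran-2-one
Conditions: ethylene glycol (5 equiv), TsOH·H2O (cat.), toluene, reflux, Dean–Stark
Reagents that add atoms: ethylene glycol, OCCO
Why: Acid-catalysed ketalisation with azeotropic removal of water should protect the aryl ketone, which forms an anisyl-stabilised oxocarbenium ion, while the vinylogous acid O4–H exchanges with the diol much more slowly.

Step 3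
Reactants: 4 4-hydroxy-6-{[2-(4-methoxyphenyl)-1,3-dioxolan-2-yl]methyl}-2H-pyran-2-one; 5 4-methylpentanoic acid
Product: 7 4-hydroxy-6-{[2-(4-methoxyphenyl)-1,3-dioxolan-2-yl]methyl}-3-(4-methylpentanoyl)-2H-pyran-2-one, via pyranone 4-O-ester 6 (not isolated)
Conditions: DCC (1.2 equiv), DMAP (0.3 equiv), toluene, rt → 60 °C
Reagents that add atoms: none
Why: Steglich esterification at O4 gives enol ester 6, and DMAP then moves the acyl group from O4 to C3 (Fries-type O-to-C migration through an acylpyridinium/pyranone enolate pair) to the chelated β-tricarbonyl 7, the usual way to 3-acyl-4-hydroxy-2-pyranones.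

Step 4
Reactants: 7 4-hydroxy-6-{[2-(4-methoxyphenyl)-1,3-dioxolan-2-yl]methyl}-3-(4-methylpentanoyl)-2H-pyran-2-one
Product: 8 4-methoxy-6-{[2-(4-methoxyphenyl)-1,3-dioxolan-2-yl]methyl}-3-(4-methylpentanoyl)-2H-pyran-2-one
Conditions: Me2SO4, K2CO3, acetone, reflux
Reagents that add atoms: dimethyl sulfate, COS(=O)(=O)OC
Why: Williamson-type O-alkylation of the vinylogous acid with a hard methylating agent should go at O4, as it does for the parent 3-acetyl compound (dehydroacetic acid), and with the ketone masked there is no second acidic site.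

Step 5
Reactants: 8 4-methoxy-6-{[2-(4-methoxyphenyl)-1,3-dioxolan-2-yl]methyl}-3-(4-methylpentanoyl)-2H-pyran-2-one; 9 1,1-dimethoxyethene
Product: 12 1-[2,6-dimethoxy-4-{[2-(4-methoxyphenyl)-1,3-dioxolan-2-yl]methyl}phenyl]-4-methylpentan-1-one, via bridged bicyclic lactone 10 (not isolated), via trimethoxycyclohexadiene 11 (not isolated)
Conditions: 9 (5 equiv), toluene, sealed tube, 130 °C
Reagents that add atoms: none
Why: The electron-rich alkene 9 adds to the electron-poor diene C3=C4–C5=C6 of 8, which is activated by the lactone carbonyl and the 3-acyl group, in an inverse-electron-demand Diels–Alder reaction; the closest known reaction type is the reaction of 3-alkoxycarbonyl-2-pyranones with ketene acetals to give ortho-alkoxybenzoates. Ring B is closed by this (4+2) cycloaddition, which forms the C6–CH2 and C3–C(OMe)2 bonds (concerted but asynchronous, or through a short-lived zwitterion) and gives the bridged lactone 10. Retro-(4+2) loss of CO2 then gives diene 11, and elimination of methanol from the acetal carbon and the neighbouring CH2 makes the ring aromatic. The two bridgehead stereocentres of 10 are transient and disappear in 11, so no stereocontrol is needed. The step needs regiocontrol, which comes from polarity matching: the nucleophilic CH2 of 9 bonds to C6, the δ-carbon of the doubly activated dienyl carbonyl system, and the acetal carbon bonds to C3, so the new methoxy group ends next to the acyl-bearing carbon. Attack at C4 with loss of its methoxy group is disfavoured because the donor makes C4 the less electrophilic terminus, proton transfer to 9 is excluded by the ketal, and the sealed-tube heating answers the LUMO-raising effect of the 4-methoxy group.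

Step 6
Reactants: 12 1-[2,6-dimethoxy-4-{[2-(4-methoxyphenyl)-1,3-dioxolan-2-yl]methyl}phenyl]-4-methylpentan-1-one
Product: 13 1-[2,6-dimethoxy-4-[2-(4-methoxyphenyl)-2-oxoethyl]phenyl]-4-methylpentan-1-one
Conditions: 1 M HCl, THF, rt
Reagents that add atoms: water, O
Why: Acid hydrolysis of the dioxolane through the anisyl-stabilised oxocarbenium ion should free the ketone, and the aryl methyl ethers and the ring B ketone are inert to dilute acid.

Step 7
Reactants: 13 1-[2,6-dimethoxy-4-[2-(4-methoxyphenyl)-2-oxoethyl]phenyl]-4-methylpentan-1-one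
Product: 14 1-[2,6-dihydroxy-4-[2-(4-methoxyphenyl)-2-oxoethyl]phenyl]-4-methylpentan-1-one (target)
Conditions: AlCl3 (6 equiv), CH2Cl2, 0 °C → reflux; 1 M HCl
Reagents that add atoms: none
Why: In this chelation-directed Lewis acid O-demethylation, aluminium bound to the ring B carbonyl oxygen is held next to each ortho methoxy oxygen in turn and chloride removes the methyl group as chloromethane, whereas the ring A methoxy group is para to its carbonyl, cannot chelate and is deactivated by the complexed ketone.

**Compound list**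
1 | 4-hydroxy-6-methyl-2H-pyran-2-one (triacetic acid lactone) | CC1=CC(O)=CC(=O)O1 | starting material
2 | methyl 4-methoxybenzoate | COC(=O)c1ccc(OC)cc1 | starting material
3 | 4-hydroxy-6-[2-(4-methoxyphenyl)-2-oxoethyl]-2H-pyran-2-one | COc1ccc(cc1)C(=O)CC1=CC(O)=CC(=O)O1 | intermediate
4 | 4-hydroxy-6-{[2-(4-methoxyphenyl)-1,3-dioxolan-2-yl]methyl}-2H-pyran-2-one | COc1ccc(cc1)C1(CC2=CC(O)=CC(=O)O2)OCCO1 | intermediate
5 | 4-methylpentanoic acid | CC(C)CCC(O)=O | starting material
6 | 6-{[2-(4-methoxyphenyl)-1,3-dioxolan-2-yl]methyl}-2-oxo-2H-pyran-4-yl 4-methylpentanoate (not isolated) | COc1ccc(cc1)C1(CC2=CC(OC(=O)CCC(C)C)=CC(=O)O2)OCCO1 | intermediate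
7 | 4-hydroxy-6-{[2-(4-methoxyphenyl)-1,3-dioxolan-2-yl]methyl}-3-(4-methylpentanoyl)-2H-pyran-2-one | COc1ccc(cc1)C1(CC2=CC(O)=C(C(=O)CCC(C)C)C(=O)O2)OCCO1 | intermediate
8 | 4-methoxy-6-{[2-(4-methoxyphenyl)-1,3-dioxolan-2-yl]methyl}-3-(4-methylpentanoyl)-2H-pyran-2-one | COc1ccc(cc1)C1(CC2=CC(OC)=C(C(=O)CCC(C)C)C(=O)O2)OCCO1 | intermediate
9 | 1,1-dimethoxyethene | C=C(OC)OC | starting material
10 | 5,8,8-trimethoxy-1-{[2-(4-methoxyphenyl)-1,3-dioxolan-2-yl]methyl}-4-(4-methylpentanoyl)-2-oxabicyclo[2.2.2]oct-5-en-3-one (racemic, not isolated) | O=C1OC2(CC3(c4ccc(OC)cc4)OCCO3)CC(OC)(OC)C1(C(=O)CCC(C)C)C(OC)=C2 | intermediate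
11 | 1-[2,6,6-trimethoxy-4-{[2-(4-methoxyphenyl)-1,3-dioxolan-2-yl]methyl}cyclohexa-1,3-dien-1-yl]-4-methylpentan-1-one (not isolated) | CC(C)CCC(=O)C1=C(OC)C=C(CC2(c3ccc(OC)cc3)OCCO2)CC1(OC)OC | intermediate
12 | 1-[2,6-dimethoxy-4-{[2-(4-methoxyphenyl)-1,3-dioxolan-2-yl]methyl}phenyl]-4-methylpentan-1-one | CC(C)CCC(=O)c1c(OC)cc(CC2(c3ccc(OC)cc3)OCCO2)cc1OC | intermediate
13 | 1-[2,6-dimethoxy-4-[2-(4-methoxyphenyl)-2-oxoethyl]phenyl]-4-methylpentan-1-one | CC(C)CCC(=O)c1c(OC)cc(CC(=O)c2ccc(OC)cc2)cc1OC | intermediate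
14 | 1-[2,6-dihydroxy-4-[2-(4-methoxyphenyl)-2-oxoethyl]phenyl]-4-methylpentan-1-one | COc1ccc(C(=O)Cc2cc(O)c(C(=O)CCC(C)C)c(O)c2)cc1 | target

Total step count: 7. Longest linear sequence: 7 steps (from 1).

**Steps most likely to fail**

1. Step 5. The cycloaddition may stall because the 4-methoxy donor raises the diene LUMO; the ketene acetal may instead add at C4 with loss of methoxide, or polymerise before it adds. Fallback (ring B taken from a resorcinol ether; sets out from 2 and 5, returns at 12): the dianion of commercial 3,5-dimethoxyphenylacetic acid (LiN(i-Pr)2, THF) would be acylated by 2 to give 2-(3,5-dimethoxyphenyl)-3-(4-methoxyphenyl)-3-oxopropanoic acid F1 (racemic, not isolated). F1 should lose CO2 on acidic work-up to give 2-(3,5-dimethoxyphenyl)-1-(4-methoxyphenyl)ethan-1-one F2. Ketalisation (ethylene glycol, TsOH, benzene, Dean–Stark) would give 2-[(3,5-dimethoxyphenyl)methyl]-2-(4-methoxyphenyl)-1,3-dioxolane F3. Directed lithiation between the two methoxy groups (n-BuLi, THF, 0 °C) and acylation with N-methoxy-N,4-dimethylpentanamide F4 (from 5 with 1,1'-carbonyldiimidazole and MeNHOMe·HCl) would give 12.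

2. Step 7. After the first cleavage the aluminium phenoxide occupies the carbonyl oxygen, so the second ortho ether may cleave slowly, and longer heating may begin to cleave the ring A ether. Fallback (the two ethers cleaved one at a time, chelation restored in between; sets out from 13, returns at 14): BCl3 (CH2Cl2, −78 → 0 °C) should remove one ortho methyl group to give 1-[2-hydroxy-6-methoxy-4-[2-(4-methoxyphenyl)-2-oxoethyl]phenyl]-4-methylpentan-1-one F5. Acetylation (Ac2O, pyridine, DMAP) would give 3-methoxy-5-[2-(4-methoxyphenyl)-2-oxoethyl]-2-(4-methylpentanoyl)phenyl acetate F6, whose carbonyl oxygen is free again to direct a second BCl3 cleavage to 3-hydroxy-5-[2-(4-methoxyphenyl)-2-oxoethyl]-2-(4-methylpentanoyl)phenyl acetate F7. K2CO3 in methanol would remove the acetate and give 14.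

3. Step 2. Under hot acid the diol may etherify O4 of the vinylogous acid or open the enol lactone instead of ketalising the deactivated anisyl ketone. Fallback (protection postponed until O4 is methylated; sets out from 3, returns at 8): 3 would be acylated with 5 (DCC, DMAP) through 6-[2-(4-methoxyphenyl)-2-oxoethyl]-2-oxo-2H-pyran-4-yl 4-methylpentanoate F8 (not isolated) to give 4-hydroxy-6-[2-(4-methoxyphenyl)-2-oxoethyl]-3-(4-methylpentanoyl)-2H-pyran-2-one F9. Me3SiCHN2 in toluene/methanol, which reacts only with the strongly acidic enol, would give 4-methoxy-6-[2-(4-methoxyphenyl)-2-oxoethyl]-3-(4-methylpentanoyl)-2H-pyran-2-one F10. Ketalisation under aprotic conditions (Me3SiOCH2CH2OSiMe3, Me3SiOTf cat., CH2Cl2, −78 → −20 °C), where no free alcohol can exchange with the 4-methoxy group, would give 8.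

Further compounds
F1 | step 5 | 2-(3,5-dimethoxyphenyl)-3-(4-methoxyphenyl)-3-oxopropanoic acid (racemic, not isolated) | COc1ccc(cc1)C(=O)C(C(O)=O)c1cc(OC)cc(OC)c1
F2 | step 5 | 2-(3,5-dimethoxyphenyl)-1-(4-methoxyphenyl)ethan-1-one | COc1ccc(cc1)C(=O)Cc1cc(OC)cc(OC)c1
F3 | step 5 | 2-[(3,5-dimethoxyphenyl)methyl]-2-(4-methoxyphenyl)-1,3-dioxolane | COc1ccc(cc1)C1(Cc2cc(OC)cc(OC)c2)OCCO1
F4 | step 5 | N-methoxy-N,4-dimethylpentanamide | CC(C)CCC(=O)N(C)OC
F5 | step 7 | 1-[2-hydroxy-6-methoxy-4-[2-(4-methoxyphenyl)-2-oxoethyl]phenyl]-4-methylpentan-1-one | CC(C)CCC(=O)c1c(O)cc(CC(=O)c2ccc(OC)cc2)cc1OC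
F6 | step 7 | 3-methoxy-5-[2-(4-methoxyphenyl)-2-oxoethyl]-2-(4-methylpentanoyl)phenyl acetate | CC(C)CCC(=O)c1c(OC(C)=O)cc(CC(=O)c2ccc(OC)cc2)cc1OC
F7 | step 7 | 3-hydroxy-5-[2-(4-methoxyphenyl)-2-oxoethyl]-2-(4-methylpentanoyl)phenyl acetate | CC(C)CCC(=O)c1c(OC(C)=O)cc(CC(=O)c2ccc(OC)cc2)cc1O
F8 | step 2 | 6-[2-(4-methoxyphenyl)-2-oxoethyl]-2-oxo-2H-pyran-4-yl 4-methylpentanoate (not isolated) | COc1ccc(cc1)C(=O)CC1=CC(OC(=O)CCC(C)C)=CC(=O)O1
F9 | step 2 | 4-hydroxy-6-[2-(4-methoxyphenyl)-2-oxoethyl]-3-(4-methylpentanoyl)-2H-pyran-2-one | COc1ccc(cc1)C(=O)CC1=CC(O)=C(C(=O)CCC(C)C)C(=O)O1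
F10 | step 2 | 4-methoxy-6-[2-(4-methoxyphenyl)-2-oxoethyl]-3-(4-methylpentanoyl)-2H-pyran-2-one | COc1ccc(cc1)C(=O)CC1=CC(OC)=C(C(=O)CCC(C)C)C(=O)O1
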